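The vessel was closed, stirred and isothermal. Each flask took the same substrate charge and a different coupling partner charge, and I wanted the target standing at the set time.

all flasks: substrate 0.10 M
- Saturday's: coupling partner 0.045 M; run made earlier
- Sunday's: coupling partner 0.47 M; run made earlier
- spring: coupling partner 0.0400 M; time 15 min
- winter: coupling partner 0.0800 M; time 15 min
- summer: coupling partner 0.150 M; time 15 min
- noon: coupling partner 0.300 M; time 15 min

| run | time / min | target / % | substrate / % |
|---|---|---|---|
| Saturday's | 1.00 | 0.8 | 82.7 |
| Saturday's | 2.00 | 0.7 | 68.9 |
| Saturday's | 3.00 | 1.9 | 57.1 |
| Saturday's | 4.00 | 1.9 | 46.9 |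
| Saturday's | 5.00 | 3.1 | 40.0 |
| Saturday's | 6.00 | 4.7 | 32.7 |
| Saturday's | 8.00 | 6.6 | 22.6 |
| Sunday's | 0.417 | 0.6 | 81.4 |
| Sunday's | 1.00 | 1.8 | 62.5 |
| Sunday's | 2.00 | 5.0 | 40.3 |
| Sunday's | 3.00 | 7.7 | 24.3 |
| Sunday's | 5.00 | 10.7 | 10.7 |
| Sunday's | 6.00 | 9.4 | 7.8 |
| Sunday's | 8.00 | 10.2 | 2.9 |

(standard deviation of a reading: 0.5 percentage points)

- steps that have been proposed: substrate -> intermediate A; coupling partner + intermediate A -> target; substrate + coupling partner -> intermediate B; coupling partner + intermediate A -> intermediate C; intermediate B <-> intermediate D; coupling partner + intermediate C -> side product; coupling partner + target -> over-reaction product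
- "hardly changes" means that all values lie within two and a half points (for a concentration: within two and a half percent of the largest)

- amount of target at the end, in percent of the substrate charged for spring, winter, summer, noon, in this order
- the course of these numbers from the first flask to the last (falls all the way / hardly changes / falls, then rises / rises, then falls / rises all the way)

The proposed steps give the substrate two doors. It turns by itself into intermediate A, or it meets the partner and becomes intermediate B, which exchanges with intermediate D and has no proposed path to target. Partner then takes intermediate A on to target or to intermediate C, which gives side product with more partner, and partner also takes target on to over-reaction product.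

I began with the first instants. Substrate fell nearly pseudo-first-order in both runs. Taken to the last reading, its constant was 0.186 min⁻¹ on Saturday and 0.443 min⁻¹ on Sunday. A straight line in [partner] through these two readings gave a slope of 0.604 M⁻¹ min⁻¹ and a partner-free part of 0.159 min⁻¹. For noon that gave 46.7 % as the A-share, the fraction of substrate leaving through intermediate A, namely the partner-free part over the whole constant at the charged [partner]. For spring the same ratio gave 86.8 %, which is larger than noon's; winter gave 76.7 % and summer 63.7 %.

In the middle of a run intermediate A piles up. On Saturday 77.4 % of the substrate had gone by 8.00 min, yet target read far less, 6.6 %. Its step needs partner, and in spring partner is the limiting reagent by charge, with less of it than of substrate.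

Late in Sunday's run target gained nothing beyond the scatter. On Sunday it read 10.7 % at 5.00 min and 10.2 % at 8.00 min, while substrate went from 10.7 % to 2.9 %. I committed to a row that rises with [partner] and then falls as the A-share shrinks, with summer highest.

The forecast gave 8 %, 13 %, 16.5 % and 14.5 %, course rises, then falls, on the ground that “Too much partner diverts substrate away from A”.

The flasks gave 10.8 %, 17.1 %, 20.1 % and 12.2 %, so the course was rises, then falls.

    substrate → intermediate A (k = 0.160 min⁻¹)
    coupling partner + intermediate A → target (k = 0.720 M⁻¹ min⁻¹)
    substrate + coupling partner → intermediate B (k = 0.680 M⁻¹ min⁻¹)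
    coupling partner + intermediate A → intermediate C (k = 0.220 M⁻¹ min⁻¹)
    intermediate B ⇌ intermediate D (K = 2.50, k = 0.570 min⁻¹)
    coupling partner + intermediate C → side product (k = 0.450 M⁻¹ min⁻¹)
    coupling partner + target → over-reaction product (k = 0.590 M⁻¹ min⁻¹)

At noon, between 7.50 min and 15.0 min, target went from 13.6 % to 12.2 % while over-reaction product went from 7.84 % to 19.6 %. Noon's A-share of 46.7 %, applied to the substrate gone, leaves 52.8 % for the other door, and intermediates B and D together held 52.0 %. Spring's A-share of 86.8 % leaves 12.3 %, and there intermediates B and D together held 10.5 %.

(The data were generated by integration with made-up constants; noise was put on by code.)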